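**Strategy.** The dimer is cut at the C4(ring C)–C8(ring D) bond into a (2S)-flavan-4-ol and (−)-epiafzelechin, and ring C of the flavan-4-ol is made by an anionic [3+3] annulation. In one operation a C,O-dianion that holds O1, the C2 stereocentre and C3 (from an enantiopure iodohydrin) adds through C3 to the formyl carbon C4 of a 2-fluorobenzaldehyde and then closes O1–C8a by SNAr at the C–F carbon of ring A. The step exploits the 1,3-relation of C4 and C8a on ring A and the para O7, which lets C4 ionise later, so that its configuration is set only in the final cation-type 4→8 coupling.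

Key step: step 3

Remark: the three starting materials in the compound list are taken as purchasable. Flavan numbering (O1, C2, C3, C4, C4a, C5–C8, C8a) is used for both units; the upper unit has rings A (benzo), B (2-aryl) and C (pyran), the lower unit rings D (benzo), E (2-aryl) and F (pyran).

Step 1
Reactants: 1 1-[4-(benzyloxy)phenyl]-2-bromoethan-1-one
Product: 2 (1R)-1-[4-(benzyloxy)phenyl]-2-bromoethan-1-ol
Conditions: (R)-2-methyl-CBS-oxazaborolidine (10 mol%), BH3·SMe2 (0.7 equiv), THF, 0 °C; then MeOH, aq. NH4Cl
Reagents that add atoms: none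
Why: Corey–Bakshi–Shibata reduction: with the aryl group as the large substituent the (R)-oxazaborolidine–borane complex should deliver hydride to the face that gives the (R)-bromohydrin (the descriptor follows from CH2Br outranking aryl); this carbinol carbon becomes C2 of ring C.

Step 2
Reactants: 2 (1R)-1-[4-(benzyloxy)phenyl]-2-bromoethan-1-ol
Product: 3 (1R)-1-[4-(benzyloxy)phenyl]-2-iodoethan-1-ol
Conditions: NaI (3 equiv), acetone, 50 °C, dark
Reagents that add atoms: sodium iodide, [Na+].[I-]
Why: Finkelstein reaction: SN2 exchange at the primary carbon driven by precipitation of NaBr; the carbinol stereocentre is not touched, and the iodide is wanted because iodine–lithium exchange is clean at −78 °C.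

Step 3
Reactants: 3 (1R)-1-[4-(benzyloxy)phenyl]-2-iodoethan-1-ol; 4 4-(benzyloxy)-2-fluorobenzaldehyde
Product: 7 (2S)-7-(benzyloxy)-2-[4-(benzyloxy)phenyl]chroman-4-ol (both C4 epimers), via dilithio alkoxide 5 (not isolated), via dilithium diolate 6 (not isolated)
Conditions: n-BuLi (1.0 equiv) then t-BuLi (2.0 equiv), Et2O/THF, −78 °C; 4, −78 °C; then KOt-Bu (1.2 equiv), DMF (ethers distilled off), 70 °C; H2O
Reagents that add atoms: none
Why: O-deprotonation and iodine–lithium exchange turn 3 into the β-oxido alkyllithium 5 (persistent at −78 °C because lithium oxide is a poor leaving group), whose carbanionic C3 adds to the formyl carbon C4 of 4 to give diolate 6, and after exchange to potassium in hot DMF the C2 alkoxide displaces fluoride at C8a through a Meisenheimer adduct. The closest known reaction types are the addition of β-oxido organolithiums to aldehydes to give 1,3-diols and the alkoxide SNAr closure of 3-(2-fluoroaryl)propan-1-ols to chromans. Ring C closes in a formal [3+3] sense by a 6-exo-trig attack of O1 on the aromatic carbon C8a. The new C4 carbinol centre is not controlled and need not be, because step 5 ionises it, while C2 is carried over unchanged from 3 since its C–O bond is never broken. The step needs C-attack on the aldehyde before any O-arylation and arylation of the C2 oxygen only; the first follows from the far higher nucleophilicity of the alkyllithium at −78 °C, the second from the fact that only O1 reaches C8a through a six-membered transition state (the C4 oxygen would have to close a four-membered ring).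

Step 4
Reactants: 8 (−)-epiafzelechin, (2R,3R)-2-(4-hydroxyphenyl)chromane-3,5,7-triol
Product: 9 (2R,3R)-5,7-bis(benzyloxy)-2-[4-(benzyloxy)phenyl]chroman-3-ol
Conditions: BnBr (3.3 equiv), K2CO3, DMF, 0 °C to rt, argon
Reagents that add atoms: benzyl bromide, BrCc1ccccc1
Why: Williamson ether synthesis: K2CO3 ionises only the three phenols, so the secondary 3-OH should stay free; the low temperature is meant to avoid base-induced opening of ring F at C2, so both stereocentres are kept.

Step 5
Reactants: 7 (2S)-7-(benzyloxy)-2-[4-(benzyloxy)phenyl]chroman-4-ol (both C4 epimers); 9 (2R,3R)-5,7-bis(benzyloxy)-2-[4-(benzyloxy)phenyl]chroman-3-ol (3 equiv)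
Product: 11 (2R,3R)-5,7-bis(benzyloxy)-8-{(2S,4R)-7-(benzyloxy)-2-[4-(benzyloxy)phenyl]chroman-4-yl}-2-[4-(benzyloxy)phenyl]chroman-3-ol, via flavan-4-yl cation 10 (not isolated)
Conditions: BF3·OEt2 (0.3 equiv), 4 Å molecular sieves, CH2Cl2, −78 to −30 °C, slow addition of 7
Reagents that add atoms: none
Why: Friedel–Crafts-type SN1 substitution: BF3 ionises either C4 epimer of 7 to the same benzylic cation 10, stabilised through ring A by the para 7-benzyloxy group, and ring D of 9 should attack through C8, its least hindered free position (C6 lies between two benzyloxy groups); pseudo-axial attack on the sofa-shaped ring C on the face anti to the equatorial C2 aryl group (chair-like, staggered about C3–C4) should give the 2,4-trans (4R) product, and the excess of 9 suppresses self-condensation of 7.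

Step 6
Reactants: 11 (2R,3R)-5,7-bis(benzyloxy)-8-{(2S,4R)-7-(benzyloxy)-2-[4-(benzyloxy)phenyl]chroman-4-yl}-2-[4-(benzyloxy)phenyl]chroman-3-ol
Product: 12 (2R,3R)-8-[(2S,4R)-7-hydroxy-2-(4-hydroxyphenyl)chroman-4-yl]-2-(4-hydroxyphenyl)chromane-3,5,7-triol
Conditions: H2 (1 atm), Pd(OH)2/C, THF/MeOH, rt
Reagents that add atoms: none
Why: Hydrogenolysis of the five benzyl aryl ethers; under neutral conditions at 1 atm the cyclic benzylic C2–O1 ethers and the doubly benzylic C4–C8 bond should be much slower to cleave, and no stereocentre is affected.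

**Compound list**

1 | 1-[4-(benzyloxy)phenyl]-2-bromoethan-1-one | O=C(CBr)c1ccc(OCc2ccccc2)cc1 | starting material
2 | (1R)-1-[4-(benzyloxy)phenyl]-2-bromoethan-1-ol | BrC[C@H](O)c1ccc(OCc2ccccc2)cc1 | intermediate
3 | (1R)-1-[4-(benzyloxy)phenyl]-2-iodoethan-1-ol | IC[C@H](O)c1ccc(OCc2ccccc2)cc1 | intermediate
4 | 4-(benzyloxy)-2-fluorobenzaldehyde | O=Cc1ccc(OCc2ccccc2)cc1F | starting material
5 | lithium (1S)-1-[4-(benzyloxy)phenyl]-2-lithioethan-1-olate (C,O-dilithio form of 3, same spatial arrangement) | [Li]C[C@H](O[Li])c1ccc(OCc2ccccc2)cc1 | intermediate (not isolated)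
6 | dilithium (1RS,3S)-1-[4-(benzyloxy)-2-fluorophenyl]-3-[4-(benzyloxy)phenyl]propane-1,3-diolate | [Li]OC(C[C@H](O[Li])c1ccc(OCc2ccccc2)cc1)c1ccc(OCc2ccccc2)cc1F | intermediate (not isolated)
7 | (2S,4RS)-7-(benzyloxy)-2-[4-(benzyloxy)phenyl]chroman-4-ol | OC1C[C@@H](c2ccc(OCc3ccccc3)cc2)Oc2cc(OCc3ccccc3)ccc12 | intermediate
8 | (−)-epiafzelechin, (2R,3R)-2-(4-hydroxyphenyl)chromane-3,5,7-triol | O[C@@H]1Cc2c(O)cc(O)cc2O[C@@H]1c1ccc(O)cc1 | starting material
9 | (2R,3R)-5,7-bis(benzyloxy)-2-[4-(benzyloxy)phenyl]chroman-3-ol | O[C@@H]1Cc2c(OCc3ccccc3)cc(OCc3ccccc3)cc2O[C@@H]1c1ccc(OCc2ccccc2)cc1 | intermediate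
10 | (2S)-7-(benzyloxy)-2-[4-(benzyloxy)phenyl]chroman-4-ylium | [CH+]1C[C@@H](c2ccc(OCc3ccccc3)cc2)Oc2cc(OCc3ccccc3)ccc12 | intermediate (not isolated)
11 | (2R,3R)-5,7-bis(benzyloxy)-8-{(2S,4R)-7-(benzyloxy)-2-[4-(benzyloxy)phenyl]chroman-4-yl}-2-[4-(benzyloxy)phenyl]chroman-3-ol | c5ccccc5COc1ccc([C@@H]2C[C@@H](c3c(OCc5ccccc5)cc(OCc5ccccc5)c4c3O[C@H](c3ccc(OCc5ccccc5)cc3)[C@H](O)C4)c3ccc(OCc5ccccc5)cc3O2)cc1 | intermediate
12 | (2R,3R)-8-[(2S,4R)-7-hydroxy-2-(4-hydroxyphenyl)chroman-4-yl]-2-(4-hydroxyphenyl)chromane-3,5,7-triol | Oc1ccc([C@@H]2C[C@@H](c3c(O)cc(O)c4c3O[C@H](c3ccc(O)cc3)[C@H](O)C4)c3ccc(O)cc3O2)cc1 | target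

**Step count.** Total: 6 steps. Longest linear sequence: 5 steps (1, 2, 3, 5, 6); step 4 is a one-step side branch.

**Steps most likely to fail**

Step 3. The β-oxido alkyllithium may lose lithium oxide (β-elimination to the styrene) before it is trapped, or fluoride displacement on the electron-rich ring A may be so slow that the diolate decomposes. The fallback sets out from 1 and 4 and comes back at 7, making the two bonds in separate operations. A Reformatsky reaction of 1 with 4 (activated Zn, THF, 0 °C to rt) should give racemic 3-[4-(benzyloxy)-2-fluorophenyl]-1-[4-(benzyloxy)phenyl]-3-hydroxypropan-1-one F1. Noyori asymmetric transfer hydrogenation of its aryl ketone with RuCl(p-cymene)[(S,S)-TsDPEN] in HCO2H/Et3N should then set the future C2 and give (1RS,3S)-1-[4-(benzyloxy)-2-fluorophenyl]-3-[4-(benzyloxy)phenyl]propane-1,3-diol F2. The isolated diol is closed by alkoxide SNAr under forcing conditions (KOt-Bu, DMSO, 90 °C) to 7.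

Step 5. Facial selectivity at the planar C4 cation may be poor (attack cis to the C2 aryl group), attack may occur through C6 or the 3-hydroxyl of 9 instead of C8, or C3 may lose a proton to give the flav-3-ene, followed by self-condensation. The fallback sets out from 7 and 8 and comes back at 12, bypassing 9 and 11. The union is run with unprotected 8 (3 equiv) under reversible protic conditions (HCl in dioxane, rt), where O-alkylation is reversible and the free phloroglucinol-type ring D is by far the strongest carbon nucleophile. This should give (2R,3R)-8-{(2S,4R)-7-(benzyloxy)-2-[4-(benzyloxy)phenyl]chroman-4-yl}-2-(4-hydroxyphenyl)chromane-3,5,7-triol F3, and its hydrogenolysis (H2, Pd(OH)2/C, THF/MeOH) gives 12.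

Step 6. Over-reduction may open the benzylic C2–O1 ethers of rings C and F, or removal of the five benzyl groups may stay incomplete. The fallback sets out from 11 and comes back at 12 by a non-reductive Lewis-acid debenzylation (BCl3, pentamethylbenzene as benzyl-cation scavenger, CH2Cl2, −78 °C; the interflavan bond of the 5-deoxy upper unit should tolerate this). No new compound is made (F0).

**Further compounds**

F1 | step 3 | 3-[4-(benzyloxy)-2-fluorophenyl]-1-[4-(benzyloxy)phenyl]-3-hydroxypropan-1-one (racemic) | O=C(CC(O)c1ccc(OCc2ccccc2)cc1F)c1ccc(OCc2ccccc2)cc1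
F2 | step 3 | (1RS,3S)-1-[4-(benzyloxy)-2-fluorophenyl]-3-[4-(benzyloxy)phenyl]propane-1,3-diol | OC(C[C@H](O)c1ccc(OCc2ccccc2)cc1)c1ccc(OCc2ccccc2)cc1F
F3 | step 5 | (2R,3R)-8-{(2S,4R)-7-(benzyloxy)-2-[4-(benzyloxy)phenyl]chroman-4-yl}-2-(4-hydroxyphenyl)chromane-3,5,7-triol | c5ccccc5COc1ccc([C@@H]2C[C@@H](c3c(O)cc(O)c4c3O[C@H](c3ccc(O)cc3)[C@H](O)C4)c3ccc(OCc5ccccc5)cc3O2)cc1
F0 | step 6 | none | none
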